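**Retrosynthetic overview**

- Target ⇐ late C7 hydroxylation (Rubottom) of the 6-keto spirolactone; ring D (γ-lactone) ⇐ desymmetrizing Baeyer–Villiger ring expansion of a spiro 3-alkoxycyclobutanone (key step, sets C13).
- Cyclobutanone ⇐ dichloroketene [2+2]/dechlorination on the exocyclic enol ether of ring C (tetrahydrofuran) ⇐ 5-exo-dig closure of a 9α-hydroxy butynyl chain.
- Side chain ⇐ propargyl opening of a 9α,11-spiro-epoxide ⇐ α-face oxygenation of the C9 ester enolate of a decalin keto ester, then reduction.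
- Decalin ⇐ acid-mediated cation–olefin closure of ring A onto the C5 enol of a ring B cyclohexanone ⇐ methyl cuprate addition to a Hagemann-type enone ⇐ asymmetric Michael/aldol annulation of prenylated methyl acetoacetate with pent-3-en-2-one.
- Ring order: B → A → C (tetrahydrofuran) → cyclobutanone → D (lactone, by ring expansion).

Assumption: positions use labdane numbering (C1–C20), α is the face opposite the C10 methyl, and if the chiral catalyst of step 2 shows the opposite sense of induction its (pseudo)enantiomer is used instead; in step 11 the sense is to be established on the first run.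

**Route**

Step 1
Reactants: 1 methyl acetoacetate; 2 prenyl bromide
Product: 3 methyl 7-methyl-3-oxooct-6-enoate
Conditions: NaH, THF, 0 °C; n-BuLi, 0 °C; then 2, 0 → 25 °C; 1 M HCl
Reagents that add atoms: none
Why: Weiler dianion alkylation, in which the terminal (γ) carbanion of the acetoacetate dianion is the more nucleophilic site and is alkylated by the allylic bromide.

Step 2
Reactants: 3 methyl 7-methyl-3-oxooct-6-enoate; 4 (E)-pent-3-en-2-one
Product: 6 methyl (1S,6R)-6-methyl-2-(4-methylpent-3-en-1-yl)-4-oxocyclohex-2-ene-1-carboxylate, via Michael adduct 5 (not isolated)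
Conditions: 9-amino-9-deoxy-epi-quinine (10 mol%), CF3CO2H (20 mol%), toluene, 25 °C; then pyrrolidine (20 mol%), AcOH (20 mol%), 60 °C
Reagents that add atoms: none
Why: Organocatalytic Robinson-type annulation in which iminium activation of 4 lets the β-keto ester add to one enone face and set C8 as R, the methyl ketone then closes ring B by enamine aldol condensation onto the keto-ester carbonyl, and the acidic C9 centre equilibrates trans to the C8 methyl.

Step 3
Reactants: 6 methyl (1S,6R)-6-methyl-2-(4-methylpent-3-en-1-yl)-4-oxocyclohex-2-ene-1-carboxylate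
Product: 7 methyl (1S,2S,6R)-2,6-dimethyl-2-(4-methylpent-3-en-1-yl)-4-oxocyclohexane-1-carboxylate
Conditions: MeLi, CuI, Et2O, −20 °C; then 6, −78 → −20 °C; 1 M HCl
Reagents that add atoms: lithium dimethylcuprate, [Li+].C[Cu-]C
Why: Cuprate 1,4-addition in which methyl attacks the β-carbon axially on the diequatorial half-chair, anti to the C8 methyl (no 1,3-diaxial clash), setting the C10 quaternary centre with its methyl cis to the ester.

Step 4
Reactants: 7 methyl (1S,2S,6R)-2,6-dimethyl-2-(4-methylpent-3-en-1-yl)-4-oxocyclohexane-1-carboxylate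
Product: 8 methyl (1S,2R,4aS,8aS)-2,5,5,8a-tetramethyl-4-oxodecahydronaphthalene-1-carboxylate
Conditions: CF3SO3H (20 mol%), (CF3)2CHOH/CH2Cl2 1:4, 0 → 25 °C
Reagents that add atoms: none
Why: Enol-terminated cation–olefin cyclization, in which protonation of the trisubstituted alkene gives the tertiary C4 cation that is captured by the C5 enol carbon to close ring A, and C5 equilibrates under the acid to the trans-fused 5α-H ketone.

Step 5
Reactants: 8 methyl (1S,2R,4aS,8aS)-2,5,5,8a-tetramethyl-4-oxodecahydronaphthalene-1-carboxylate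
Product: 9 Δ6 triethylsilyl enol ether of keto ester 8
Conditions: LiN(iPr)2 (1.05 equiv), THF, −78 °C; Et3SiCl, −78 → 0 °C
Reagents that add atoms: chlorotriethylsilane, CC[Si](Cl)(CC)CC
Why: Kinetic enolization at the only accessible α-methylene (C7) and O-silylation mask the C6 ketone for the basic and reducing steps that follow.

Step 6
Reactants: 9 Δ6 triethylsilyl enol ether of keto ester 8
Product: 11 9α-hydroxy-9β-(hydroxymethyl) Δ6 triethylsilyl enol ether, via hydroperoxy ester 10 (not isolated)
Conditions: LiN(iPr)2 (2 equiv), THF/DMPU, −78 → −20 °C; O2, −78 °C; then LiAlH4, 0 → 25 °C; H2O/NaOH work-up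
Reagents that add atoms: dioxygen, O=O
Why: Ester enolate oxygenation then hydride reduction, in which O2 traps the hindered exocyclic enolate from the α-face (anti to the axial C10 methyl) to set the 9α-oxygen and LiAlH4 cleaves the O–O bond and reduces the ester to the primary alcohol.

Step 7
Reactants: 11 9α-hydroxy-9β-(hydroxymethyl) Δ6 triethylsilyl enol ether
Product: 12 9α,11-spiro-epoxide
Conditions: NaH (2.5 equiv), 1-tosylimidazole (1.05 equiv), THF, 0 → 25 °C
Reagents that add atoms: none
Why: One-pot Williamson-type epoxide formation, in which the primary alkoxide is sulfonylated selectively and displaced by the tertiary C9 alkoxide (3-exo-tet), so C9 keeps its configuration.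

Step 8
Reactants: 12 9α,11-spiro-epoxide; 13 1-(trimethylsilyl)propyne
Product: 15 9α-hydroxy-9β-(but-3-ynyl)-4,4,8α,10β-tetramethyl-trans-decalin-6-one, via silylated alkynol 14 (not isolated)
Conditions: 13, n-BuLi, TMEDA, THF, −78 → 0 °C; then 12, DMPU, 0 → 40 °C; then Bu4NF, THF, 25 °C
Reagents that add atoms: none
Why: SN2 epoxide opening at the CH2 terminus by the propargyllithium builds C11–C14 without touching C9, and fluoride then removes the alkynyl silyl group and cleaves the silyl enol ether to release the C6 ketone.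

Step 9
Reactants: 15 9α-hydroxy-9β-(but-3-ynyl)-4,4,8α,10β-tetramethyl-trans-decalin-6-one
Product: 16 9α,13-epoxy-15,16-dinorlabd-13(14)-en-6-one
Conditions: AuCl (5 mol%), K2CO3 (10 mol%), MeCN, 25 °C
Reagents that add atoms: none
Why: Gold-catalysed 5-exo-dig hydroalkoxylation (cycloisomerization) of the 4-pentyn-1-ol unit closes ring C with retention at C9 and leaves an exocyclic enol ether.

Step 10
Reactants: 16 9α,13-epoxy-15,16-dinorlabd-13(14)-en-6-one; 17 trichloroacetyl chloride
Product: 19 spirocyclobutanone, via dichlorocyclobutanone 18 (not isolated)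
Conditions: 17, Zn(Cu), Et2O/DME, 0 → 25 °C; then Zn dust, AcOH, 25 °C
Reagents that add atoms: none
Why: Ketene [2+2] cycloaddition (the ketene carbonyl carbon bonds to the nucleophilic CH2 terminus of the enol ether) followed by reductive dechlorination, which makes the two ring methylenes constitutionally equal so that C13 is only prostereogenic.

Step 11
Reactants: 19 spirocyclobutanone
Product: 20 (13R)-9α,13-epoxy-6-oxolabdan-15,16-olide
Conditions: 3,3'-bis(2,4,6-triisopropylphenyl)-H8-BINOL hydrogen phosphate (10 mol%, the enantiomer that gives 13R), 30% aq. H2O2 (1.5 equiv), CHCl3, −40 °C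
Reagents that add atoms: hydrogen peroxide, OO
Why: Proposed new method: catalyst-controlled Baeyer–Villiger ring expansion that chooses between the two diastereotopic methylenes of a 3-alkoxy-3-alkyl spirocyclobutanone — the phosphoric acid holds the Criegee perhydrate by two hydrogen bonds (P=O···H–O and P–OH···O–O), only the methylene antiperiplanar to the locked O–O bond migrates (with retention), and because the chiral pocket must place the bulky decalin-bearing C12 arm outside and the small ether oxygen inside, the catalyst enantiomer can be chosen so that the methylene on the C8 side of ring C migrates to oxygen, closing the γ-lactone and setting C13 as R, while the strained cyclobutanone reacts far faster than the hindered C6 cyclohexanone; the closest known reaction type is the chiral phosphoric acid/H2O2 (or Sc(OTf)3–N,N'-dioxide/m-CPBA) Baeyer–Villiger desymmetrization of prochiral 3-substituted cyclobutanones, not yet shown for 3-alkoxy spirocyclobutanones or for diastereotopic-group selection inside a chiral polycycle.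

Step 12
Reactants: 20 (13R)-9α,13-epoxy-6-oxolabdan-15,16-olide
Product: 23 (13R)-9α,13-epoxy-7β-hydroxy-6-oxolabdan-15,16-olide (target), via silyl enol ether 21 (not isolated), via 7-epi ketol 22 (not isolated)
Conditions: Me3SiOTf, Et3N, CH2Cl2, −20 °C; dimethyldioxirane, acetone, −40 °C; aq. citric acid; then DBU (10 mol%), CH2Cl2, 0 °C
Reagents that add atoms: dimethyldioxirane, CC1(C)OO1
Why: Rubottom oxidation after soft enolization, in which the dioxirane epoxidises the Δ6 silyl enol ether from the less hindered α-face and catalytic DBU then equilibrates the α-ketol to the equatorial 7β-alcohol (7R) without touching the lactone.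

**Compound list**

1 | methyl acetoacetate | COC(=O)CC(C)=O | starting material
2 | prenyl bromide (1-bromo-3-methylbut-2-ene) | CC(C)=CCBr | starting material
3 | methyl 7-methyl-3-oxooct-6-enoate | COC(=O)CC(=O)CCC=C(C)C | intermediate
4 | (E)-pent-3-en-2-one | C/C=C/C(C)=O | starting material
5 | Michael adduct, methyl 7-methyl-3-oxo-2-[(2R)-4-oxopentan-2-yl]oct-6-enoate (epimers at C2) | COC(=O)C(C(=O)CCC=C(C)C)[C@H](C)CC(C)=O | intermediate
6 | methyl (1S,6R)-6-methyl-2-(4-methylpent-3-en-1-yl)-4-oxocyclohex-2-ene-1-carboxylate | C[C@@H]1CC(=O)C=C(CCC=C(C)C)[C@H]1C(=O)OC | intermediate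
7 | methyl (1S,2S,6R)-2,6-dimethyl-2-(4-methylpent-3-en-1-yl)-4-oxocyclohexane-1-carboxylate | C[C@@H]1CC(=O)C[C@](C)(CCC=C(C)C)[C@H]1C(=O)OC | intermediate
8 | methyl (1S,2R,4aS,8aS)-2,5,5,8a-tetramethyl-4-oxodecahydronaphthalene-1-carboxylate (trans-decalin; 6-oxo, 8α-Me, 9β-CO2Me, 10β-Me, 5α-H) | C[C@@H]1CC(=O)[C@H]2C(C)(C)CCC[C@]2(C)[C@H]1C(=O)OC | intermediate
9 | Δ6 triethylsilyl enol ether of keto ester 8 | C[C@@H]1C=C(O[Si](CC)(CC)CC)[C@H]2C(C)(C)CCC[C@]2(C)[C@H]1C(=O)OC | intermediate
10 | 9α-hydroperoxy ester of 9 | C[C@@H]1C=C(O[Si](CC)(CC)CC)[C@H]2C(C)(C)CCC[C@]2(C)[C@@]1(OO)C(=O)OC | intermediate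
11 | 9α-hydroxy-9β-(hydroxymethyl) Δ6 triethylsilyl enol ether (diol) | C[C@@H]1C=C(O[Si](CC)(CC)CC)[C@H]2C(C)(C)CCC[C@]2(C)[C@@]1(O)CO | intermediate
12 | 9α,11-spiro-epoxide (oxygen on the α-face of C9; Δ6 triethylsilyl enol ether) | C[C@@H]1C=C(O[Si](CC)(CC)CC)[C@H]2C(C)(C)CCC[C@]2(C)[C@@]13CO3 | intermediate
13 | 1-(trimethylsilyl)propyne | CC#C[Si](C)(C)C | starting material
14 | 9α-hydroxy-9β-[4-(trimethylsilyl)but-3-ynyl] Δ6 triethylsilyl enol ether | C[C@@H]1C=C(O[Si](CC)(CC)CC)[C@H]2C(C)(C)CCC[C@]2(C)[C@@]1(O)CCC#C[Si](C)(C)C | intermediate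
15 | (5S,8R,9R,10S)-9α-hydroxy-9β-(but-3-ynyl)-4,4,8α,10β-tetramethyl-trans-decalin-6-one | C[C@@H]1CC(=O)[C@H]2C(C)(C)CCC[C@]2(C)[C@@]1(O)CCC#C | intermediate
16 | (5S,8R,9R,10S)-9α,13-epoxy-15,16-dinorlabd-13(14)-en-6-one (spiro 2-methylenetetrahydrofuran) | C[C@@H]1CC(=O)[C@H]2C(C)(C)CCC[C@]2(C)[C@@]12CCC(=C)O2 | intermediate
17 | trichloroacetyl chloride | ClC(=O)C(Cl)(Cl)Cl | starting material
18 | spiro 2,2-dichlorocyclobutanone (CCl2 on C13; C13 epimers) | C[C@@H]1CC(=O)[C@H]2C(C)(C)CCC[C@]2(C)[C@@]12CCC3(CC(=O)C3(Cl)Cl)O2 | intermediate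
19 | spirocyclobutanone (5-oxaspiro[3.4]octan-2-one unit, spiro at C9 with 9α-oxygen, on the 6-oxo decalin) | C[C@@H]1CC(=O)[C@H]2C(C)(C)CCC[C@]2(C)[C@@]12CCC3(CC(=O)C3)O2 | intermediate
20 | (5S,8R,9R,10S,13R)-9α,13-epoxy-6-oxolabdan-15,16-olide | C[C@@H]1CC(=O)[C@H]2C(C)(C)CCC[C@]2(C)[C@@]12CC[C@@]1(COC(=O)C1)O2 | intermediate
21 | Δ6 trimethylsilyl enol ether of 20 | C[C@@H]1C=C(O[Si](C)(C)C)[C@H]2C(C)(C)CCC[C@]2(C)[C@@]12CC[C@@]1(COC(=O)C1)O2 | intermediate
22 | 7α-hydroxy epimer of the target (7-epi ketol) | C[C@@H]1[C@H](O)C(=O)[C@H]2C(C)(C)CCC[C@]2(C)[C@@]12CC[C@@]1(COC(=O)C1)O2 | intermediate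
23 | (5S,7R,8R,9R,10S,13R)-9α,13-epoxy-7β-hydroxy-6-oxolabdan-15,16-olide (CNP0291402.1) | C[C@@H]1[C@@H](O)C(=O)[C@H]2C(C)(C)CCC[C@]2(C)[C@@]12CC[C@@]1(COC(=O)C1)O2 | target

**Totals and risk**

Total steps: 12. Longest linear sequence: 12 (all starting materials are commercial).

The three steps most likely to fail:

Step 11 (the proposed group-selective Baeyer–Villiger ring expansion). The catalyst may not distinguish the two methylenes well enough. The fallback uses known chemistry, sets out from 19 and comes back at 20. Compound 19 is oxidised without stereocontrol (m-CPBA, NaHCO3, CH2Cl2, 0 °C; the established ring expansion of 3-alkoxycyclobutanones) to a roughly 1:1 mixture of 20 and the (13S)-spirolactone F1, which are separated by chromatography. F1 is then recycled with KOt-Bu (cat.) in THF: retro-oxa-Michael opening gives the 9α-hydroxy butenolide F2, which recloses by 5-exo oxa-Michael addition to a 20/F1 mixture for another separation. Stereocontrol at C13 thus moves from the catalyst to separation plus thermodynamic recycling.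

Step 4 (ring A closure through the simple ketone enol). A Prins-type closure onto the carbonyl or incomplete cyclization could compete. The fallback sets out from 6 and comes back at 8. Compound 6 is treated with lithium dimethylcuprate in the presence of Me3SiCl and the regio-defined trimethylsilyl enol ether F3 is isolated. Hg(OTf)2 (MeCN, −20 °C; then aq. NaCl) activates the trisubstituted alkene and the silyl enol ether closes ring A (mercury-induced cation–olefin cyclization) to the 3β-chloromercurio keto ester F4. Bu3SnH/AIBN then removes mercury to give 8.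

Step 8 (SN2 opening of the epoxide at a neopentyl-type carbon). The opening may be too slow, or the epoxide may rearrange. The fallback sets out from 11 and comes back at 16. The primary alcohol of 11 is oxidised (SO3·pyridine, DMSO, Et3N) to the α-hydroxy aldehyde F5. Wittig olefination (Ph3P=CHCO2Me) gives the (E)-enoate F6. Conjugate reduction ([(Ph3P)CuH]6, PhSiH3) and lactonisation of the resulting γ-hydroxy ester give the spiro-γ-lactone F7. Methylenation with Cp2TiMe2 (toluene, 70 °C) gives the exocyclic enol ether F8, and Bu4NF cleaves its silyl enol ether to return 16.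

**Further compounds**

F1 | step 11 | (13S)-9α,13-epoxy-6-oxolabdan-15,16-olide (C13 epimer of 20) | C[C@@H]1CC(=O)[C@H]2C(C)(C)CCC[C@]2(C)[C@@]12CC[C@]1(COC(=O)C1)O2
F2 | step 11 | ring-opened 9α-hydroxy butenolide (9α-hydroxy-6-oxolabd-13-en-15,16-olide) | C[C@@H]1CC(=O)[C@H]2C(C)(C)CCC[C@]2(C)[C@@]1(O)CCC1=CC(=O)OC1
F3 | step 4 | trimethylsilyl enol ether of 7 (C5=C6) | C[C@@H]1CC(O[Si](C)(C)C)=C[C@](C)(CCC=C(C)C)[C@H]1C(=O)OC
F4 | step 4 | 3β-chloromercurio derivative of keto ester 8 | C[C@@H]1CC(=O)[C@H]2C(C)(C)[C@@H]([Hg]Cl)CC[C@]2(C)[C@H]1C(=O)OC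
F5 | step 8 | 9α-hydroxy-9β-formyl Δ6 triethylsilyl enol ether | C[C@@H]1C=C(O[Si](CC)(CC)CC)[C@H]2C(C)(C)CCC[C@]2(C)[C@@]1(O)C=O
F6 | step 8 | (E)-enoate, methyl 3-(9α-hydroxy decalin-9β-yl)acrylate as Δ6 triethylsilyl enol ether | C[C@@H]1C=C(O[Si](CC)(CC)CC)[C@H]2C(C)(C)CCC[C@]2(C)[C@@]1(O)/C=C/C(=O)OC
F7 | step 8 | spiro-γ-lactone (9α,13-olide, Δ6 triethylsilyl enol ether) | C[C@@H]1C=C(O[Si](CC)(CC)CC)[C@H]2C(C)(C)CCC[C@]2(C)[C@@]12CCC(=O)O2
F8 | step 8 | Δ6 triethylsilyl enol ether of 16 | C[C@@H]1C=C(O[Si](CC)(CC)CC)[C@H]2C(C)(C)CCC[C@]2(C)[C@@]12CCC(=C)O2
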